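Ring A, the cyclohexane that carries the exocyclic methylene (C1–C5 and C10; C5/C10 ring fusion, C4 the methylene carbon), is treated as a masked 4-ketone and thus as the adduct of a 2-silyloxy diene (C5=C4–C3=C2) and an alkene (C10=C1). Since C5 and C10 are already joined through C6–C9, the cycloaddition is intramolecular: one operation forms C1–C2 and C5–C10, closes both rings of the trans-decalin and sets C5 and C10 from the preset C8/C9 pair. The precursor is an acyclic vinyl ketone bearing an (E)-vinyl sulfone; its C8/C9 stereocentres come from a cyclopentanone template that is opened by ozonolysis.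

Key step: step 15

Remarks
- Numbering: terpenoid numbering of the decalin is used for atoms (ring A = C1–C5, C10; ring B = C5–C10; C8 carries CH3, C9 carries CH3 and the arylmethyl group). Ts = 4-methylphenylsulfonyl, "tosyloxy" = OTs.
- Assumption: in step 6 the enantiomer of the carbene ligand that gives the (3S) enolate 8 is used.
- Assumption: the sulfonyl-bearing carbon in 24–26 is drawn as expected for suprafacial addition to the E alkene; this centre is erased in step 17.
- Ylide 15 is prepared (step 9) because its commercial supply is not assumed.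

Step 1
Reactants: 1 5-bromo-2-hydroxy-3-methoxybenzaldehyde
Product: 2 5-bromo-2,3-dihydroxybenzaldehyde
Conditions: BBr3, CH2Cl2, −78 °C → rt; aqueous work-up
Reagents that add atoms: none
Why: BBr3-mediated aryl methyl ether cleavage should free the catechol while the aldehyde and the aryl bromide are untouched.

Step 2
Reactants: 2 5-bromo-2,3-dihydroxybenzaldehyde
Product: 3 5-bromo-2,3-bis(tosyloxy)benzaldehyde
Conditions: TsCl (2.4 equiv), Et3N, DMAP (cat.), CH2Cl2, 0 °C → rt
Reagents that add atoms: 4-methylbenzenesulfonyl chloride, Cc1ccc(cc1)S(=O)(=O)Cl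
Why: DMAP-catalysed O-sulfonylation of both phenols; aryl tosylates should resist the later ozone, Lewis-acid, palladium and enolate steps and are meant to leave reductively in step 17.

Step 3
Reactants: 3 5-bromo-2,3-bis(tosyloxy)benzaldehyde
Product: 4 methyl 3-formyl-4,5-bis(tosyloxy)benzoate
Conditions: Pd(OAc)2 (2 mol %), Xantphos (4 mol %), CO (1 atm), MeOH, Et3N, toluene, 70 °C
Reagents that add atoms: carbon monoxide, [C-]#[O+]; methanol, CO
Why: Palladium-catalysed methoxycarbonylation of the aryl bromide (oxidative addition to zerovalent palladium, CO insertion, methanolysis), selective for C–Br over the two C–OTs bonds.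

Step 4
Reactants: 4 methyl 3-formyl-4,5-bis(tosyloxy)benzoate
Product: 5 methyl 3-(hydroxymethyl)-4,5-bis(tosyloxy)benzoate
Conditions: NaBH4, THF/MeOH, 0 °C
Reagents that add atoms: none
Why: Chemoselective borohydride reduction of the aldehyde; the methyl ester and the aryl sulfonates should not react at 0 °C.

Step 5
Reactants: 5 methyl 3-(hydroxymethyl)-4,5-bis(tosyloxy)benzoate
Product: 6 methyl 3-(bromomethyl)-4,5-bis(tosyloxy)benzoate
Conditions: PBr3, CH2Cl2, 0 °C
Reagents that add atoms: phosphorus tribromide, BrP(Br)Br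
Why: Conversion of the benzylic alcohol into the bromide (SN2 on the bromophosphite) gives the alkylating agent.

Step 6
Reactants: 7 2-methylcyclopent-2-en-1-one; 6 methyl 3-(bromomethyl)-4,5-bis(tosyloxy)benzoate
Product: 9 methyl 3-{[(1R,2S)-1,2-dimethyl-5-oxocyclopentyl]methyl}-4,5-bis(tosyloxy)benzoate, via magnesium enolate 8 (not isolated)
Conditions: 7 (1.2 equiv), MeMgBr (1.15 equiv), Cu(OTf)2 (3 mol %), chiral imidazolinium carbene precursor (4 mol %), Et2O, −30 °C; then 6 (1.0 equiv), DMPU, THF, −30 °C → rt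
Reagents that add atoms: methylmagnesium bromide, C[Mg]Br
Why: Copper-catalysed asymmetric conjugate addition followed by enolate alkylation (three-component coupling): the chiral copper–carbene catalyst sets C8, and the benzylic bromide attacks the enolate face anti to the new methyl group, which sets quaternary C9 with the two methyl groups cis.

Step 7
Reactants: 9 methyl 3-{[(1R,2S)-1,2-dimethyl-5-oxocyclopentyl]methyl}-4,5-bis(tosyloxy)benzoate
Product: 11 methyl 3-{[(1R,5S)-1,5-dimethyl-2-(trifluoromethylsulfonyloxy)cyclopent-2-en-1-yl]methyl}-4,5-bis(tosyloxy)benzoate, via potassium enolate 10 (not isolated)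
Conditions: KN(SiMe3)2, THF, −78 °C; then PhNTf2, −78 → 0 °C
Reagents that add atoms: N-phenylbis(trifluoromethanesulfonimide), O=S(=O)(N(c1ccccc1)S(=O)(=O)C(F)(F)F)C(F)(F)F
Why: Regiospecific enolisation (C9 is quaternary, so only the CH2 side can enolise) and O-triflation of the enolate.

Step 8
Reactants: 11 methyl 3-{[(1R,5S)-1,5-dimethyl-2-(trifluoromethylsulfonyloxy)cyclopent-2-en-1-yl]methyl}-4,5-bis(tosyloxy)benzoate
Product: 12 methyl 3-{[(1R,5S)-1,5-dimethylcyclopent-2-en-1-yl]methyl}-4,5-bis(tosyloxy)benzoate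
Conditions: Pd(OAc)2 (5 mol %), PPh3 (10 mol %), HCO2H, Bu3N, DMF, 60 °C
Reagents that add atoms: none
Why: Palladium-catalysed formate reduction of the enol triflate (oxidative addition, decarboxylation of formate, reductive elimination) should give the cyclopentene without touching the stereocentres or the aryl sulfonates.

Step 9
Reactants: 13 benzyl 2-bromopropanoate
Product: 15 benzyl 2-(triphenylphosphoranylidene)propanoate, via phosphonium bromide 14 (not isolated)
Conditions: PPh3, toluene, 80 °C; then aq. NaOH, CH2Cl2, rt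
Reagents that add atoms: triphenylphosphine, c1ccc(cc1)P(c1ccccc1)c1ccccc1
Why: Quaternisation of PPh3 by the α-bromo ester (SN2) and deprotonation of the salt give the stabilised Wittig ylide.

Step 10
Reactants: 12 methyl 3-{[(1R,5S)-1,5-dimethylcyclopent-2-en-1-yl]methyl}-4,5-bis(tosyloxy)benzoate
Product: 17 methyl 3-[(2R,3S)-2-formyl-2,3-dimethyl-5-oxopentyl]-4,5-bis(tosyloxy)benzoate, via secondary ozonide 16 (not isolated)
Conditions: O3, CH2Cl2, −78 °C; then PPh3, −78 °C → rt
Reagents that add atoms: ozone, [O-][O+]=O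
Why: Ozonolysis with reductive work-up cleaves the ring C10=C6 bond and releases the acyclic C6–C10 chain as a dialdehyde with C8 and C9 intact; the electron-poor arene is inert and the C10 aldehyde has no α-hydrogen.

Step 11
Reactants: 17 methyl 3-[(2R,3S)-2-formyl-2,3-dimethyl-5-oxopentyl]-4,5-bis(tosyloxy)benzoate; 15 benzyl 2-(triphenylphosphoranylidene)propanoate
Product: 18 benzyl (2E,5S,6R)-6-formyl-7-[5-(methoxycarbonyl)-2,3-bis(tosyloxy)phenyl]-2,5,6-trimethylhept-2-enoate
Conditions: 15 (1.05 equiv), CH2Cl2, rt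
Reagents that add atoms: none
Why: Wittig olefination with a stabilised ylide, E-selective and chemoselective for the unhindered CH2–CHO because the other aldehyde sits on the quaternary carbon.

Step 12
Reactants: 18 benzyl (2E,5S,6R)-6-formyl-7-[5-(methoxycarbonyl)-2,3-bis(tosyloxy)phenyl]-2,5,6-trimethylhept-2-enoate
Product: 19 (5S,6R)-6-formyl-7-[5-(methoxycarbonyl)-2,3-bis(tosyloxy)phenyl]-2,5,6-trimethylheptanoic acid
Conditions: H2 (1 atm), Pd/C (10%), EtOAc, rt
Reagents that add atoms: none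
Why: Heterogeneous hydrogenation saturates the conjugated C=C bond and hydrogenolyses the benzyl ester in one operation; C5 forms as a mixture of epimers, which is irrelevant because C5 is enolised in step 15.

Step 13
Reactants: 19 (5S,6R)-6-formyl-7-[5-(methoxycarbonyl)-2,3-bis(tosyloxy)phenyl]-2,5,6-trimethylheptanoic acid
Product: 20 (5S,6R,7E)-6-{[5-(methoxycarbonyl)-2,3-bis(tosyloxy)phenyl]methyl}-2,5,6-trimethyl-8-(phenylsulfonyl)oct-7-enoic acid
Conditions: (EtO)2P(O)CH2SO2Ph (1.3 equiv), NaH (2.5 equiv), THF, 0 °C → rt; then 1 M HCl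
Reagents that add atoms: diethyl [(phenylsulfonyl)methyl]phosphonate, CCOP(=O)(CS(=O)(=O)c1ccccc1)OCC
Why: Horner–Wadsworth–Emmons olefination of the non-enolisable aldehyde with the sulfonyl-stabilised phosphonate should give the (E)-vinyl sulfone, the acid being carried as its sodium salt.

Step 14
Reactants: 20 (5S,6R,7E)-6-{[5-(methoxycarbonyl)-2,3-bis(tosyloxy)phenyl]methyl}-2,5,6-trimethyl-8-(phenylsulfonyl)oct-7-enoic acid
Product: 22 (7S,8R,9E)-8-{[5-(methoxycarbonyl)-2,3-bis(tosyloxy)phenyl]methyl}-4,7,8-trimethyl-10-(phenylsulfonyl)deca-1,9-dien-3-one, via acid chloride 21 (not isolated)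
Conditions: (COCl)2, DMF (cat.), CH2Cl2, 0 °C → rt; evaporate; then Bu3SnCH=CH2, Pd(PPh3)4 (5 mol %), toluene, 60 °C
Reagents that add atoms: tributyl(vinyl)stannane, C=C[Sn](CCCC)(CCCC)CCCC
Why: Acid chloride formation followed by palladium-catalysed acylation of the vinylstannane (Stille ketone synthesis) gives the vinyl ketone under neutral conditions that spare the vinyl sulfone, the ester and the sulfonates.

Step 15
Reactants: 22 (7S,8R,9E)-8-{[5-(methoxycarbonyl)-2,3-bis(tosyloxy)phenyl]methyl}-4,7,8-trimethyl-10-(phenylsulfonyl)deca-1,9-dien-3-one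
Product: 25 methyl 3-{[(1R,2S,4aS,8S,8aS)-1,2,4a-trimethyl-5-oxo-8-(phenylsulfonyl)decahydronaphthalen-1-yl]methyl}-4,5-bis(tosyloxy)benzoate, via silyl dienol ether 23 (not isolated), via silyl enol ether cycloadduct 24 (not isolated)
Conditions: Me3SiCl, Et3N, ZnCl2 (0.3 equiv), toluene, 150 °C (sealed tube, dilute); then 1 M HCl, THF, rt
Reagents that add atoms: none
Why: Silylation of the ketone (Me3SiCl/Et3N/ZnCl2) gives the 2-silyloxy diene 23 (C5=C4(OSiMe3)–C3=C2), whose C4=C5 isomers equilibrate through the ketone, and the isomer with the chain trans to the vinyl group adds across the (E)-vinyl sulfone (C10=C1) in a concerted, asynchronous intramolecular Diels–Alder reaction; the closest known reaction type is the thermal cyclisation of 2-silyloxy-1,7,9-decatrienes made in situ from enones (intramolecular double Michael reaction under silylating conditions). Ring A is closed by the [4+2] itself through both new bonds (C1–C2 and C5–C10), and ring B by the C5–C10 bond alone, as a six-membered ring fused through the C6–C9 tether in a chair. Regiochemistry is fixed by the tether and is also the matched one, since the nucleophilic enol ether carbon C5 meets the β-carbon C10 of the vinyl sulfone. The trans ring fusion (C5–CH3 anti to C10–H) comes from the transition state with the sulfonyl group endo and both forming ring-A bonds equatorial on the tether chair, and C1 follows from the E geometry of the sulfone. The face is chosen by the preset C8/C9 pair: the chair with C8–CH3 and the C9 arylmethyl group equatorial and only C9–CH3 axial is preferred over the one with C8–CH3 and the arylmethyl group axial, which gives (5S,10S) as needed; this facial preference and the ring fusion are the selectivities the step needs, and both rest on modest energy differences. Acid work-up hydrolyses the silyl enol ether 24 to ketone 25.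

Step 16
Reactants: 25 methyl 3-{[(1R,2S,4aS,8S,8aS)-1,2,4a-trimethyl-5-oxo-8-(phenylsulfonyl)decahydronaphthalen-1-yl]methyl}-4,5-bis(tosyloxy)benzoate
Product: 26 methyl 3-{[(1R,2S,4aS,8S,8aS)-1,2,4a-trimethyl-5-methylidene-8-(phenylsulfonyl)decahydronaphthalen-1-yl]methyl}-4,5-bis(tosyloxy)benzoate
Conditions: Zn, CH2Br2, TiCl4 (reagent pre-formed in THF, −40 → 5 °C); then 25, CH2Cl2, 0 °C → rt
Reagents that add atoms: dibromomethane, BrCBr
Why: Titanium–zinc methylenation (Takai–Lombardo reagent) should convert the hindered ketone next to quaternary C5 into the exocyclic methylene without base and without attacking the methyl ester or the sulfonates.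

Step 17
Reactants: 26 methyl 3-{[(1R,2S,4aS,8S,8aS)-1,2,4a-trimethyl-5-methylidene-8-(phenylsulfonyl)decahydronaphthalen-1-yl]methyl}-4,5-bis(tosyloxy)benzoate
Product: 27 methyl 4,5-dihydroxy-3-{[(1R,2S,4aS,8aS)-1,2,4a-trimethyl-5-methylidenedecahydronaphthalen-1-yl]methyl}benzoate (dictyoceratin A)
Conditions: Na/Hg (5% Na), Na2HPO4, MeOH/THF, −20 °C → rt, argon; then aq. NH4Cl
Reagents that add atoms: none
Why: Buffered sodium amalgam (reductive desulfonylation as in the Julia sequence) should cleave the C1–SO2Ph bond and both aryl O–SO2 bonds by electron transfer, leaving the isolated alkene and the benzoate intact, so that C1 becomes CH2 and the catechol is freed.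

Compound list

1 | 5-bromo-2-hydroxy-3-methoxybenzaldehyde | O=Cc1cc(Br)cc(OC)c1O | starting material
2 | 5-bromo-2,3-dihydroxybenzaldehyde | O=Cc1cc(Br)cc(O)c1O | intermediate
3 | 5-bromo-2,3-bis(tosyloxy)benzaldehyde | O=Cc1cc(Br)cc(OS(=O)(=O)c2ccc(C)cc2)c1OS(=O)(=O)c1ccc(C)cc1 | intermediate
4 | methyl 3-formyl-4,5-bis(tosyloxy)benzoate | O=Cc1cc(C(=O)OC)cc(OS(=O)(=O)c2ccc(C)cc2)c1OS(=O)(=O)c1ccc(C)cc1 | intermediate
5 | methyl 3-(hydroxymethyl)-4,5-bis(tosyloxy)benzoate | OCc1cc(C(=O)OC)cc(OS(=O)(=O)c2ccc(C)cc2)c1OS(=O)(=O)c1ccc(C)cc1 | intermediate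
6 | methyl 3-(bromomethyl)-4,5-bis(tosyloxy)benzoate | BrCc1cc(C(=O)OC)cc(OS(=O)(=O)c2ccc(C)cc2)c1OS(=O)(=O)c1ccc(C)cc1 | intermediate
7 | 2-methylcyclopent-2-en-1-one | CC1=CCCC1=O | starting material
8 | bromomagnesium (3S)-2,3-dimethylcyclopent-1-en-1-olate | Br[Mg]OC1=C(C)[C@@H](C)CC1 | intermediate (not isolated)
9 | methyl 3-{[(1R,2S)-1,2-dimethyl-5-oxocyclopentyl]methyl}-4,5-bis(tosyloxy)benzoate (ring methyl groups cis, arylmethyl trans to the C2 methyl) | O=C1[C@](C)(Cc2cc(C(=O)OC)cc(OS(=O)(=O)c3ccc(C)cc3)c2OS(=O)(=O)c2ccc(C)cc2)[C@@H](C)CC1 | intermediate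
10 | potassium (4S,5R)-5-{[5-(methoxycarbonyl)-2,3-bis(tosyloxy)phenyl]methyl}-4,5-dimethylcyclopent-1-en-1-olate | [K+].[O-]C1=CC[C@H](C)[C@@]1(C)Cc1cc(C(=O)OC)cc(OS(=O)(=O)c2ccc(C)cc2)c1OS(=O)(=O)c1ccc(C)cc1 | intermediate (not isolated)
11 | methyl 3-{[(1R,5S)-1,5-dimethyl-2-(trifluoromethylsulfonyloxy)cyclopent-2-en-1-yl]methyl}-4,5-bis(tosyloxy)benzoate | O=S(=O)(OC1=CC[C@H](C)[C@@]1(C)Cc1cc(C(=O)OC)cc(OS(=O)(=O)c2ccc(C)cc2)c1OS(=O)(=O)c1ccc(C)cc1)C(F)(F)F | intermediate
12 | methyl 3-{[(1R,5S)-1,5-dimethylcyclopent-2-en-1-yl]methyl}-4,5-bis(tosyloxy)benzoate | C1=CC[C@H](C)[C@@]1(C)Cc1cc(C(=O)OC)cc(OS(=O)(=O)c2ccc(C)cc2)c1OS(=O)(=O)c1ccc(C)cc1 | intermediate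
13 | benzyl 2-bromopropanoate (racemic) | CC(Br)C(=O)OCc1ccccc1 | starting material
14 | [1-(benzyloxy)-1-oxopropan-2-yl]triphenylphosphonium bromide | CC(C(=O)OCc1ccccc1)[P+](c1ccccc1)(c1ccccc1)c1ccccc1.[Br-] | intermediate (not isolated)
15 | benzyl 2-(triphenylphosphoranylidene)propanoate | CC(C(=O)OCc1ccccc1)=P(c1ccccc1)(c1ccccc1)c1ccccc1 | intermediate
16 | secondary ozonide of 12: methyl 3-{[(2R,3S)-2,3-dimethyl-6,7,8-trioxabicyclo[3.2.1]octan-2-yl]methyl}-4,5-bis(tosyloxy)benzoate (both bridgehead diastereomers) | O1OC2C[C@H](C)[C@@](C)(Cc3cc(C(=O)OC)cc(OS(=O)(=O)c4ccc(C)cc4)c3OS(=O)(=O)c3ccc(C)cc3)C1O2 | intermediate (not isolated)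
17 | methyl 3-[(2R,3S)-2-formyl-2,3-dimethyl-5-oxopentyl]-4,5-bis(tosyloxy)benzoate | O=C[C@](C)(Cc1cc(C(=O)OC)cc(OS(=O)(=O)c2ccc(C)cc2)c1OS(=O)(=O)c1ccc(C)cc1)[C@@H](C)CC=O | intermediate
18 | benzyl (2E,5S,6R)-6-formyl-7-[5-(methoxycarbonyl)-2,3-bis(tosyloxy)phenyl]-2,5,6-trimethylhept-2-enoate | O=C[C@](C)(Cc1cc(C(=O)OC)cc(OS(=O)(=O)c2ccc(C)cc2)c1OS(=O)(=O)c1ccc(C)cc1)[C@@H](C)C/C=C(\C)C(=O)OCc1ccccc1 | intermediate
19 | (5S,6R)-6-formyl-7-[5-(methoxycarbonyl)-2,3-bis(tosyloxy)phenyl]-2,5,6-trimethylheptanoic acid (both C2 epimers) | O=C[C@](C)(Cc1cc(C(=O)OC)cc(OS(=O)(=O)c2ccc(C)cc2)c1OS(=O)(=O)c1ccc(C)cc1)[C@@H](C)CCC(C)C(=O)O | intermediate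
20 | (5S,6R,7E)-6-{[5-(methoxycarbonyl)-2,3-bis(tosyloxy)phenyl]methyl}-2,5,6-trimethyl-8-(phenylsulfonyl)oct-7-enoic acid (both C2 epimers) | O=S(=O)(c1ccccc1)/C=C/[C@](C)(Cc1cc(C(=O)OC)cc(OS(=O)(=O)c2ccc(C)cc2)c1OS(=O)(=O)c1ccc(C)cc1)[C@@H](C)CCC(C)C(=O)O | intermediate
21 | (5S,6R,7E)-6-{[5-(methoxycarbonyl)-2,3-bis(tosyloxy)phenyl]methyl}-2,5,6-trimethyl-8-(phenylsulfonyl)oct-7-enoyl chloride | O=S(=O)(c1ccccc1)/C=C/[C@](C)(Cc1cc(C(=O)OC)cc(OS(=O)(=O)c2ccc(C)cc2)c1OS(=O)(=O)c1ccc(C)cc1)[C@@H](C)CCC(C)C(=O)Cl | intermediate (not isolated)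
22 | (7S,8R,9E)-8-{[5-(methoxycarbonyl)-2,3-bis(tosyloxy)phenyl]methyl}-4,7,8-trimethyl-10-(phenylsulfonyl)deca-1,9-dien-3-one (both C4 epimers) | O=S(=O)(c1ccccc1)/C=C/[C@](C)(Cc1cc(C(=O)OC)cc(OS(=O)(=O)c2ccc(C)cc2)c1OS(=O)(=O)c1ccc(C)cc1)[C@@H](C)CCC(C)C(=O)C=C | intermediate
23 | (3Z,7S,8R,9E)-8-{[5-(methoxycarbonyl)-2,3-bis(tosyloxy)phenyl]methyl}-4,7,8-trimethyl-10-(phenylsulfonyl)-3-(trimethylsilyloxy)deca-1,3,9-triene (reacting isomer, chain trans to the vinyl group) | O=S(=O)(c1ccccc1)/C=C/[C@](C)(Cc1cc(C(=O)OC)cc(OS(=O)(=O)c2ccc(C)cc2)c1OS(=O)(=O)c1ccc(C)cc1)[C@@H](C)CC/C(C)=C(/C=C)O[Si](C)(C)C | intermediate (not isolated)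
24 | methyl 3-{[(1R,2S,4aS,8S,8aS)-1,2,4a-trimethyl-8-(phenylsulfonyl)-5-(trimethylsilyloxy)-1,2,3,4,4a,7,8,8a-octahydronaphthalen-1-yl]methyl}-4,5-bis(tosyloxy)benzoate | C[Si](C)(C)OC1=CC[C@H](S(=O)(=O)c3ccccc3)[C@H]2[C@](C)(Cc3cc(C(=O)OC)cc(OS(=O)(=O)c4ccc(C)cc4)c3OS(=O)(=O)c3ccc(C)cc3)[C@@H](C)CC[C@]12C | intermediate (not isolated)
25 | methyl 3-{[(1R,2S,4aS,8S,8aS)-1,2,4a-trimethyl-5-oxo-8-(phenylsulfonyl)decahydronaphthalen-1-yl]methyl}-4,5-bis(tosyloxy)benzoate (trans-decalin, sulfonyl cis to the ring-fusion hydrogen) | O=C1CC[C@H](S(=O)(=O)c3ccccc3)[C@H]2[C@](C)(Cc3cc(C(=O)OC)cc(OS(=O)(=O)c4ccc(C)cc4)c3OS(=O)(=O)c3ccc(C)cc3)[C@@H](C)CC[C@]12C | intermediate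
26 | methyl 3-{[(1R,2S,4aS,8S,8aS)-1,2,4a-trimethyl-5-methylidene-8-(phenylsulfonyl)decahydronaphthalen-1-yl]methyl}-4,5-bis(tosyloxy)benzoate | C=C1CC[C@H](S(=O)(=O)c3ccccc3)[C@H]2[C@](C)(Cc3cc(C(=O)OC)cc(OS(=O)(=O)c4ccc(C)cc4)c3OS(=O)(=O)c3ccc(C)cc3)[C@@H](C)CC[C@]12C | intermediate
27 | methyl 4,5-dihydroxy-3-{[(1R,2S,4aS,8aS)-1,2,4a-trimethyl-5-methylidenedecahydronaphthalen-1-yl]methyl}benzoate (dictyoceratin A) | C=C1CCC[C@H]2[C@](C)(Cc3cc(C(=O)OC)cc(O)c3O)[C@@H](C)CC[C@]12C | target

Total step count: 17. Longest linear sequence: 16 steps (steps 1–8 and 10–17, from 1); step 9 is a one-step side branch.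

Steps most likely to fail

1. Step 15 (key cycloaddition). What may go wrong: slow closure at the congested C5–C10 bond, with loss of the diene by hydrolysis or polymerisation of the vinyl ketone; or poor discrimination between the two faces set by C8/C9 and between trans and cis ring fusion at 150 °C. Fallback, stepwise and at low temperature, from 22: LiN(SiMe3)2, THF, −78 → 0 °C should form the C5 enolate, which adds 6-exo to the vinyl sulfone (Michael addition; enolate geometry is irrelevant here). Protonation gives the monocyclic keto sulfone F1 with ring B closed. KOtBu (cat.), t-BuOH/THF, 0 °C → rt then closes ring A by 6-endo Michael addition of the α-sulfonyl carbanion onto the vinyl ketone and equilibrates the sulfonyl group to the equatorial position. This returns to the route at 25.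

2. Step 6 (conjugate addition and alkylation). What may go wrong: insufficient enantioface selection on the five-membered enone, or slow C-alkylation of the fully substituted magnesium enolate, so that proton transfer and attack on the sulfonate or ester groups of 6 compete. Fallback from 7: the same copper-catalysed methyl addition is quenched with Me3SiCl/Et3N and the silyl enol ether F2 is isolated (and its enantiomeric purity checked). MeLi, THF, 0 °C then releases the regiodefined lithium enolate F3, which is alkylated with 6 in THF/DMPU at −40 °C → rt, anti to the C8 methyl group. This returns to the route at 9.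

3. Step 17 (global reductive desulfonylation). What may go wrong: incomplete cleavage of the hindered secondary C–S bond after the aryl sulfonates are already gone, leaving an oxidation-prone catecholate under prolonged reduction. Fallback from 26, in two separate operations: Mg, MeOH, rt should cleave only the two aryl O–SO2 bonds and give the catechol sulfone F4; SmI2, HMPA, THF, −20 °C then cleaves the C–SO2Ph bond by single-electron transfer. This returns to the route at 27.

Further compounds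

F1 | step 15 | methyl 3-{[1,3,6-trimethyl-2-(phenylsulfonylmethyl)-3-(prop-2-enoyl)cyclohexyl]methyl}-4,5-bis(tosyloxy)benzoate (ring B closed; C5 acryloyl and C10 CH2SO2Ph both equatorial; C5, C8, C9, C10 as in 25) | C=CC(=O)[C@@]1(C)CC[C@H](C)[C@@](C)(Cc2cc(C(=O)OC)cc(OS(=O)(=O)c3ccc(C)cc3)c2OS(=O)(=O)c2ccc(C)cc2)[C@@H]1CS(=O)(=O)c1ccccc1
F2 | step 6 | [(3S)-2,3-dimethylcyclopent-1-en-1-yl]oxy(trimethyl)silane | C[Si](C)(C)OC1=C(C)[C@@H](C)CC1
F3 | step 6 | lithium (3S)-2,3-dimethylcyclopent-1-en-1-olate | [Li+].[O-]C1=C(C)[C@@H](C)CC1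
F4 | step 17 | methyl 4,5-dihydroxy-3-{[(1R,2S,4aS,8S,8aS)-1,2,4a-trimethyl-5-methylidene-8-(phenylsulfonyl)decahydronaphthalen-1-yl]methyl}benzoate | C=C1CC[C@H](S(=O)(=O)c3ccccc3)[C@H]2[C@](C)(Cc3cc(C(=O)OC)cc(O)c3O)[C@@H](C)CC[C@]12C
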